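## Structural features

The target is a chromanone acid. A cis-2,3-dimethyl-2,3-dihydropyran-4-one (ring C: O1, C2, C3, C4) is fused through C4a=C8a to a dearomatized phloroglucinol ring (ring A: C4a, C5 to C8, C8a), a vinylogous acid with its enol at C5 and ketones at C4 and C7. C8 is a quaternary stereocentre (R) carrying a prenyl group and, through one methylene, a cis-2,2-dimethyl-3-isopropenylcyclobutane (1S,3R); C6 carries a 1-propyl-2-carboxyethyl chain with an (S) centre. The six stereocentres form four sets that cannot relay information to one another: C2/C3 (adjacent, cis, 2R,3S), C8, the side-chain carbon, and the two cyclobutane carbons, which face each other across the ring. Fragile points are C3 (alpha to the C4 ketone, cis less stable than trans, ring C opens by retro-oxa-Michael reaction under base) and the isopropenylcyclobutane, whose protonation gives a cyclobutylcarbinyl cation that opens or ring-expands. The olefins also rule out late hydrogenation. The real difficulties are the strained cis-cyclobutane, the quaternary C8 with no neighbouring controller, and the regiochemistry of a fully substituted ring A. Ring A with its C6 chain and C5 oxygen is a masked 4-alkyl-3,4-dihydrocoumarin, which settles that regiochemistry and protects the acid. The key step exploits the fact that the cyclobutylmethyl unit (ring carbons C1' to C4', gem-dimethyl carbon C2', isopropenyl on C3', exocyclic CH2 on C1') is atom for atom a lavandulyl chain in which the C2'–C3' bond joins the isopropenyl carbon to the inner carbon of the prenyl arm.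

## Logic of the disconnections

19 to 18: the acyl C–O bond between the C5 oxygen and the side-chain carboxyl is re-formed. The resulting enol lactone hides the acid, blocks the C5 oxygen and leaves the C7 oxygen as the only free one in the aromatic precursors. The forward step must open a lactone without touching C3; this is easy because 18 is a vinylogous anhydride.

18 to 16 and 17: the C8–CH2 bond of the prenyl group is cut. The quaternary centre is recognised as a dearomatized phenol carbon, so ring A becomes aromatic and the C8 stereocentre disappears. The forward step demands C- over O-alkylation, attack at this ortho carbon and not at the lactone-bearing one, and facial control from a catalyst, since no stereocentre is near.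

16 to 14 and 5: the aryl–CH2 bond is cut into a nucleophilic ring carbon (the only unsubstituted one) and an aldehyde carbon. This splits the molecule into two halves of similar size. The forward step must run under conditions mild enough for the isopropenylcyclobutane and must reduce the quinone methide before it tautomerizes.

5 to 4 to 3: functional-group changes only (aldehyde, alcohol, acetate). The forward oxidation must not epimerize the ring carbon next to the carbonyl.

3 to 2: the cyclobutane bond C2'–C3' is cut with transposition of the isopropenyl double bond (a retro-ene operation). One ring and one stereocentre are removed, and the remaining centre is that of a chiral-pool terpene. The forward step must choose the four-membered closure and the cis ring and must not scramble the existing centre.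

2 to 1: the acetyl C–O bond; a trivial acylation.

14 to 13 to 11 and 12: the propyl group is taken back to a propenyl group, and the C4–C(alkenyl) bond is cut. Reducing a 4-propylcoumarin instead would need either hydride reagents, which attack the ring C ketone, or base-opened hydrogenation, which endangers C9. Conjugate addition to the flat coumarin sets this centre by catalyst control under neutral conditions. The demand is sufficient reactivity of an electron-rich coumarin.

11 to 10: the O7–C8 bond of ring C is cut (retro-oxa-Michael). Both ring C centres are lost at once. The regiochemistry is certain in the forward sense, because the second oxygen ortho to the enone is tied up in the lactone. The forward step must be kinetically controlled to give the cis isomer.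

10 to 8 and 9: the aryl–acyl bond is cut (Friedel–Crafts). The forward step relies on the known preference of 5,7-dihydroxycoumarins for C8.

8 to 6 and 7: the C4–C4a and O1–C2 bonds of the coumarin are cut, leading to a symmetric triphenol and a three-carbon ester, with no regiochemical issue.

## Other disconnections considered

Alternative 1: The cut goes through ring A (C7–C6, C5–C4a and, formally, C8–C7). Ring A is assembled from cyclobutenone A2 (C7, C4a, C8a, C8 with both C8 substituents) and siloxyalkyne A3 (C6 with its side chain, C5). On heating, A2 would open to a vinylketene, add A3, and pass through 4π opening and 6π closure to dienone A1, which cannot aromatize because C8 is blocked.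
- In its favour: the substitution pattern of ring A follows from the connectivity of the partners, so the regiochemistry that the chosen plan secures with the lactone is no issue at all; on this point the alternative is the better one. The cascade is a known pericyclic sequence, and A3 brings in the side-chain centre from an independent synthesis.
- Against it here: C8 becomes a trigonal vinylketene terminus, so its configuration in A2 is erased and re-formed in the 6π closure with only remote centres to bias it. A1 is therefore expected as a mixture of C8 epimers, where the chosen plan offers catalyst control. Ring C is still missing and would have to be added to a sensitive dienone. A2 still needs the cyclobutylmethyl group, so the four-membered ring is not addressed.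
- Comparison: on mechanism it equals the coupling steps of the chosen plan and is more certain than its key step; on step economy it is longer.

Alternative 2: The cut removes two cyclobutane bonds and leads to amide A5 and allyl silyl ether A6. Triflic anhydride and a hindered pyridine would turn A5 into a keteniminium triflate, which adds across the terminal olefin of A6; hydrolysis gives cyclobutanone A4, with the CH2O-bearing centre set by the C2-symmetric pyrrolidine, used as the enantiomer giving the (3R) ketone.
- In its favour: an established cycloaddition with predictable regiochemistry, no free carbocation and no unfavourable equilibrium. On mechanistic security it is clearly the better of the two.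
- Against it here: A4 lacks the isopropenyl carbons and the second stereocentre. The ketone would have to be homologated to the cis-acetyl compound and methylenated before desilylation gives 4, about four to five further steps against one. Unactivated monosubstituted olefins are the less reactive partners, and the auxiliary is costly.
- Comparison: both plans converge on 4. The alternative is about twice as long to that point but rests on known chemistry, and it would be preferred whenever the isomerization of 2 does not deliver.

Alternative 3: The cut goes through ring C (C2–C3 and O1–C8a) and leads to acetaldehyde and diene A8, which already holds C8 with both substituents and C7 as a methyl ester. A chiral Schiff-base complex of trivalent chromium chloride would bring acetaldehyde endo onto the (Z)-configured diene terminus; acid would then expel methanol to give dihydropyranone A7.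
- In its favour: the cis relation of C2 and C3 comes directly from the endo transition state and the absolute sense from the catalyst, without an equilibrium-prone oxa-Michael step; on this point it is at least the equal of the quinine step. C8 would be set earlier by enolate alkylation, which is better precedented than dearomative prenylation; on C8 the alternative is the better one.
- Against it here: the diene carbon that bonds to oxygen is fully substituted and sits next to a quaternary carbon, and the catalyst has to overrule the C8 centre. Ring A must then be built around C8 (C4a–C5, C5–C6, C6–C7, the C6 chain and its centre) with base-mediated acylations that endanger C3. The cyclobutane must be in hand before the first step.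
- Comparison: longer and linear; its key step is known chemistry where that of the chosen plan is not; the difficulty moves from C8 to the late construction of ring A.

Key step: step 2

Assumption: (R)-lavandulol is bought enantioenriched; if only the racemate is at hand, lipase-mediated acetylation is taken to give 2 directly, so the route does not grow.

Assumption: the antipode of each chiral catalyst in steps 2, 7, 8 and 11 is the one suggested by analogy with simpler substrates; in each case the other antipode is equally accessible if the sense on these substrates is reversed.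

Convention: tricyclic intermediates are numbered as benzo[1,2-b:3,4-b']dipyrans: O1, C2 (lactone carbonyl), C3, C4 (side-chain carbon), C4a, C5 (OH), C6 (free ring carbon), C6a, O7, C8, C9, C10 (ketone), C10a, C10b. C6, C8 and C9 of this numbering are C8, C2 and C3 of the target's chromanone numbering.

## Route

Step 1
Reactants: 1 (R)-lavandulol
Product: 2 (R)-lavandulyl acetate
Conditions: Ac2O, pyridine, DMAP (cat.), CH2Cl2, 0 °C to rt
Reagents that add atoms: acetic anhydride, CC(=O)OC(C)=O
Why: DMAP-catalysed acylation of a primary alcohol; the stereocentre is not involved.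

Step 2
Reactants: 2 (R)-lavandulyl acetate
Product: 3 [(1R,3R)-2,2-dimethyl-3-(prop-1-en-2-yl)cyclobutyl]methyl acetate (cis)
Conditions: confined imidodiphosphorimidate (IDPi) Brønsted acid with N-perfluoroalkylsulfonyl groups and 3,3'-aryl-substituted BINOL units, matched enantiomer (5–10 mol %), methylcyclohexane, −20 to 0 °C; Et3N quench at the conversion maximum; recovered 2 recycled
Reagents that add atoms: none
Why: Proposed new method: the acid protonates the terminal CH2 of the isopropenyl group of 2, the tertiary cation held as a contact ion pair is attacked by the inner carbon of the prenyl olefin to give an exocyclic tertiary cation, and the counter-anion removes a methyl proton, which forms the isopropenyl group of 3 and returns the acid (overall a stepwise intramolecular ene reaction). The closest known reaction types are confined-acid protonations of unactivated 1,1-disubstituted olefins followed by cation–olefin cyclization or 1,2-shift, and the enzymatic closure of the lavandulyl cation to a cyclobutane. The one ring closed is the cyclobutane, by 4-exo-trig attack, the prenyl double bond staying outside the new ring. The one new stereocentre, the isopropenyl-bearing ring carbon, is controlled by the existing (R) centre: in the puckered transition state the CH2OAc group and the developing 2-propyl cation both sit pseudo-equatorial, which is the cis ring, and the matched catalyst enantiomer reinforces this. Three selectivities are needed: protonation of the 1,1-disubstituted and not the trisubstituted olefin (the latter leads by six-membered closure to the cyclolavandulyl ring), attack through the inner olefin carbon, and methyl deprotonation in preference to ring expansion or loss of the proton at the (R) centre. The terminal methylene is the most accessible basic site for a buried proton, only inner-carbon attack gives a tertiary cation, and a tightly paired basic counter-anion over the exocyclic cation should make proton loss faster than a skeletal shift. The isomerization is estimated to be thermoneutral to somewhat uphill (one π bond exchanged for one σ bond against about 26 kcal/mol of ring strain, partly offset by the gem-dimethyl group), so the catalyst can at best reach the equilibrium ratio, hence low temperature, early quench and recycling.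

Step 3
Reactants: 3 [(1R,3R)-2,2-dimethyl-3-(prop-1-en-2-yl)cyclobutyl]methyl acetate
Product: 4 [(1R,3R)-2,2-dimethyl-3-(prop-1-en-2-yl)cyclobutyl]methanol
Conditions: K2CO3 (cat.), MeOH, rt
Reagents that add atoms: none
Why: base-catalysed transesterification of a primary acetate; neutral work-up keeps acid away from the isopropenylcyclobutane.

Step 4
Reactants: 4 [(1R,3R)-2,2-dimethyl-3-(prop-1-en-2-yl)cyclobutyl]methanol
Product: 5 (1R,3R)-2,2-dimethyl-3-(prop-1-en-2-yl)cyclobutane-1-carbaldehyde
Conditions: TEMPO (10 mol %), PhI(OAc)2 (1.1 equiv), CH2Cl2, rt; used at once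
Reagents that add atoms: none
Why: oxoammonium oxidation of a primary alcohol stops at the aldehyde and leaves olefins alone; the medium is non-basic, so the ring carbon next to the carbonyl should not epimerize (the cis isomer is in any case the more stable).

Step 5
Reactants: 6 phloroglucinol; 7 ethyl propiolate
Product: 8 5,7-dihydroxycoumarin
Conditions: ZnCl2 (1 equiv), dioxane, 95 °C
Reagents that add atoms: none
Why: Lewis-acid-promoted hydroarylation of the propiolate by the symmetric triphenol followed by lactonization (Pechmann-type coumarin synthesis); symmetry removes any regiochemical question.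

Step 6
Reactants: 8 5,7-dihydroxycoumarin; 9 tigloyl chloride
Product: 10 5,7-dihydroxy-8-[(E)-2-methylbut-2-enoyl]coumarin
Conditions: AlCl3 (4 equiv), PhNO2, rt to 60 °C; cold dilute HCl work-up
Reagents that add atoms: none
Why: Friedel–Crafts acylation; C8 is the usual site of acylation in 5,7-dihydroxycoumarins, and the minor C6 isomer is removed by crystallization. The reaction is stopped before the enone cyclizes.

Step 7
Reactants: 10 5,7-dihydroxy-8-[(E)-2-methylbut-2-enoyl]coumarin
Product: 11 (8R,9S)-5-hydroxy-8,9-dimethyl-8,9-dihydro-2H,10H-benzo[1,2-b:3,4-b']dipyran-2,10-dione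
Conditions: (−)-quinine (20 mol %), PhCl, 15 °C
Reagents that add atoms: none
Why: alkaloid-catalysed asymmetric intramolecular oxa-Michael addition; only the C7 hydroxyl flanks the enone, since the other ortho oxygen is the lactone oxygen. The amine–hydroxyl pair of quinine selects the enone face for O–C8 bond formation (8R), and kinetic protonation of the enol on the face away from the new C8 methyl group gives the cis (9S) centre.

Step 8
Reactants: 11 (8R,9S)-5-hydroxy-8,9-dimethyl-8,9-dihydro-2H,10H-benzo[1,2-b:3,4-b']dipyran-2,10-dione; 12 (E)-prop-1-enylboronic acid
Product: 13 (4R,8R,9S)-5-hydroxy-8,9-dimethyl-4-[(E)-prop-1-enyl]-3,4,8,9-tetrahydro-2H,10H-benzo[1,2-b:3,4-b']dipyran-2,10-dione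
Conditions: Rh(acac)(C2H4)2 (5 mol %), (R)-Segphos (5.5 mol %), 12 (4 equiv), dioxane/H2O (10:1), 60 °C
Reagents that add atoms: none
Why: rhodium-catalysed asymmetric conjugate addition of an organoboronic acid to a coumarin (Hayashi–Miyaura reaction) under neutral conditions that leave the aryl ketone and the cis ring C alone. The C4 centre is set by the bisphosphine, which exposes one face of the enoate to the alkenylrhodium species; (4R) here becomes (4S) after step 9 only because the priorities change.

Step 9
Reactants: 13 (4R,8R,9S)-5-hydroxy-8,9-dimethyl-4-[(E)-prop-1-enyl]-3,4,8,9-tetrahydro-2H,10H-benzo[1,2-b:3,4-b']dipyran-2,10-dione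
Product: 14 (4S,8R,9S)-5-hydroxy-8,9-dimethyl-4-propyl-3,4,8,9-tetrahydro-2H,10H-benzo[1,2-b:3,4-b']dipyran-2,10-dione
Conditions: H2 (1 atm), palladium on carbon (Pd/C, 10 %), EtOAc, rt
Reagents that add atoms: none
Why: heterogeneous hydrogenation of the only C=C bond; the vinylogous-ester ketone and the lactone are inert under these conditions and no stereocentre is touched.

Step 10
Reactants: 14 (4S,8R,9S)-5-hydroxy-8,9-dimethyl-4-propyl-3,4,8,9-tetrahydro-2H,10H-benzo[1,2-b:3,4-b']dipyran-2,10-dione; 5 (1R,3R)-2,2-dimethyl-3-(prop-1-en-2-yl)cyclobutane-1-carbaldehyde
Product: 16 (4S,8R,9S)-6-{[(1S,3R)-2,2-dimethyl-3-(prop-1-en-2-yl)cyclobutyl]methyl}-5-hydroxy-8,9-dimethyl-4-propyl-3,4,8,9-tetrahydro-2H,10H-benzo[1,2-b:3,4-b']dipyran-2,10-dione, via ortho-quinone methide 15 (not isolated)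
Conditions: diethyl 2,6-dimethyl-1,4-dihydropyridine-3,5-dicarboxylate (Hantzsch ester, 1.5 equiv), (PhO)2P(O)OH (20 mol %), 4 Å molecular sieves, 1,2-dichloroethane, 40 °C
Reagents that add atoms: none
Why: reductive Friedel–Crafts alkylation: acid-catalysed ortho-hydroxyalkylation at the only free ring carbon and loss of water give quinone methide 15, which the Hantzsch ester reduces by conjugate hydride transfer. The weak phosphoric acid should not protonate the isopropenyl group, and no stereocentre is formed; the cyclobutane centre next to the new CH2 is kept as long as reduction outruns tautomerization of 15.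

Step 11
Reactants: 16 (4S,8R,9S)-6-{[(1S,3R)-2,2-dimethyl-3-(prop-1-en-2-yl)cyclobutyl]methyl}-5-hydroxy-8,9-dimethyl-4-propyl-3,4,8,9-tetrahydro-2H,10H-benzo[1,2-b:3,4-b']dipyran-2,10-dione; 17 prenyl acetate
Product: 18 (4S,6R,8R,9S)-6-{[(1S,3R)-2,2-dimethyl-3-(prop-1-en-2-yl)cyclobutyl]methyl}-8,9-dimethyl-6-(3-methylbut-2-enyl)-4-propyl-3,4,8,9-tetrahydro-2H-benzo[1,2-b:3,4-b']dipyran-2,5,10(6H)-trione
Conditions: Pd2(dba)3·CHCl3 (2.5 mol %), (R,R)-N,N'-(cyclohexane-1,2-diyl)bis[2-(diphenylphosphino)benzamide] (7.5 mol %), 17 (1.5 equiv), Cs2CO3 (1.1 equiv), toluene, 0 °C to rt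
Reagents that add atoms: none
Why: palladium-catalysed asymmetric dearomative allylic alkylation (Tsuji–Trost reaction): the caesium phenoxide attacks the unsubstituted terminus of the π-prenyl complex of divalent palladium through C6, the less hindered and more electron-rich ortho carbon. O-prenylation is reversible under zerovalent palladium, while C-alkylation is not. The quaternary C6 centre (R) is set by the chiral pocket of the bisphosphine, which differentiates the two faces of the planar phenoxide.

Step 12
Reactants: 18 (4S,6R,8R,9S)-6-{[(1S,3R)-2,2-dimethyl-3-(prop-1-en-2-yl)cyclobutyl]methyl}-8,9-dimethyl-6-(3-methylbut-2-enyl)-4-propyl-3,4,8,9-tetrahydro-2H-benzo[1,2-b:3,4-b']dipyran-2,5,10(6H)-trione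
Product: 19 (3S)-3-[(2R,3S,8R)-8-{[(1S,3R)-2,2-dimethyl-3-(prop-1-en-2-yl)cyclobutyl]methyl}-5-hydroxy-2,3-dimethyl-8-(3-methylbut-2-enyl)-4,7-dioxo-3,4,7,8-tetrahydro-2H-chromen-6-yl]hexanoic acid (target)
Conditions: LiOH (3 equiv), THF/H2O (3:1), 0 °C, short; then cold 0.5 M HCl to pH 3
Reagents that add atoms: lithium hydroxide, [Li+].[OH-]
Why: the enol lactone of 18 is a vinylogous anhydride, so hydroxide opens it quickly at 0 °C and releases the stabilized triketone enolate. Once that anion is formed the proton at C3 (chromanone numbering) is far less acidic, so the cis ring C should survive; cold dilute acid protonates the carboxylate and the enol without harming the isopropenylcyclobutane.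

## Compound list

1 | (R)-lavandulol, (2R)-5-methyl-2-(prop-1-en-2-yl)hex-4-en-1-ol | CC(C)=CC[C@@H](CO)C(C)=C | starting material
2 | (R)-lavandulyl acetate | CC(C)=CC[C@@H](COC(C)=O)C(C)=C | intermediate
3 | [(1R,3R)-2,2-dimethyl-3-(prop-1-en-2-yl)cyclobutyl]methyl acetate (cis) | C=C(C)[C@H]1C[C@@H](COC(C)=O)C1(C)C | intermediate
4 | [(1R,3R)-2,2-dimethyl-3-(prop-1-en-2-yl)cyclobutyl]methanol | C=C(C)[C@H]1C[C@@H](CO)C1(C)C | intermediate
5 | (1R,3R)-2,2-dimethyl-3-(prop-1-en-2-yl)cyclobutane-1-carbaldehyde | C=C(C)[C@H]1C[C@@H](C=O)C1(C)C | intermediate
6 | phloroglucinol | Oc1cc(O)cc(O)c1 | starting material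
7 | ethyl propiolate | C#CC(=O)OCC | starting material
8 | 5,7-dihydroxycoumarin | O=C1C=Cc2c(O)cc(O)cc2O1 | intermediate
9 | tigloyl chloride, (E)-2-methylbut-2-enoyl chloride | C/C=C(\C)C(Cl)=O | starting material
10 | 5,7-dihydroxy-8-[(E)-2-methylbut-2-enoyl]coumarin | C/C=C(\C)C(=O)c1c(O)cc(O)c2C=CC(=O)Oc12 | intermediate
11 | (8R,9S)-5-hydroxy-8,9-dimethyl-8,9-dihydro-2H,10H-benzo[1,2-b:3,4-b']dipyran-2,10-dione | O=C1Oc2c(C=C1)c(O)cc1O[C@H](C)[C@H](C)C(=O)c12 | intermediate
12 | (E)-prop-1-enylboronic acid | C/C=C/B(O)O | starting material
13 | (4R,8R,9S)-5-hydroxy-8,9-dimethyl-4-[(E)-prop-1-enyl]-3,4,8,9-tetrahydro-2H,10H-benzo[1,2-b:3,4-b']dipyran-2,10-dione | C/C=C/[C@H]1CC(=O)Oc2c1c(O)cc1O[C@H](C)[C@H](C)C(=O)c12 | intermediate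
14 | (4S,8R,9S)-5-hydroxy-8,9-dimethyl-4-propyl-3,4,8,9-tetrahydro-2H,10H-benzo[1,2-b:3,4-b']dipyran-2,10-dione | CCC[C@H]1CC(=O)Oc2c1c(O)cc1O[C@H](C)[C@H](C)C(=O)c12 | intermediate
15 | ortho-quinone methide from 14 and 5: 6-(cyclobutylmethylidene)-2,5,10-trione, exocyclic C=C geometry not defined | CCC[C@H]1CC(=O)OC2=C1C(=O)C(=C[C@@H]3C[C@H](C(C)=C)C3(C)C)C1=C2C(=O)[C@@H](C)[C@@H](C)O1 | intermediate (not isolated)
16 | (4S,8R,9S)-6-{[(1S,3R)-2,2-dimethyl-3-(prop-1-en-2-yl)cyclobutyl]methyl}-5-hydroxy-8,9-dimethyl-4-propyl-3,4,8,9-tetrahydro-2H,10H-benzo[1,2-b:3,4-b']dipyran-2,10-dione | CCC[C@H]1CC(=O)Oc2c1c(O)c(C[C@@H]3C[C@H](C(C)=C)C3(C)C)c1O[C@H](C)[C@H](C)C(=O)c12 | intermediate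
17 | prenyl acetate, 3-methylbut-2-enyl acetate | CC(C)=CCOC(C)=O | starting material
18 | (4S,6R,8R,9S)-6-{[(1S,3R)-2,2-dimethyl-3-(prop-1-en-2-yl)cyclobutyl]methyl}-8,9-dimethyl-6-(3-methylbut-2-enyl)-4-propyl-3,4,8,9-tetrahydro-2H-benzo[1,2-b:3,4-b']dipyran-2,5,10(6H)-trione | C=C(C)[C@H]1C[C@@H](C[C@@]2(CC=C(C)C)C(=O)C3=C(OC(=O)C[C@@H]3CCC)C4=C2O[C@H](C)[C@H](C)C4=O)C1(C)C | intermediate
19 | (3S)-3-[(2R,3S,8R)-8-{[(1S,3R)-2,2-dimethyl-3-(prop-1-en-2-yl)cyclobutyl]methyl}-5-hydroxy-2,3-dimethyl-8-(3-methylbut-2-enyl)-4,7-dioxo-3,4,7,8-tetrahydro-2H-chromen-6-yl]hexanoic acid | C=C(C)[C@H]1C[C@@H](C[C@@]2(CC=C(C)C)C(=O)C([C@@H](CCC)CC(=O)O)=C(O)C3=C2O[C@H](C)[C@H](C)C3=O)C1(C)C | target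

## Step count, longest sequence, risks and fallbacks

Total: 12 steps. Longest linear sequence: 8 steps (steps 5 to 12, from 6 to 19); the terpene branch is 7 steps (steps 1 to 4, then 10 to 12).

Step 2 (key step, proposed new method).
- What may go wrong:
  - capture of the tertiary cation by the acetate carbonyl as a six-membered acetoxonium ion, which would hold the catalyst as a resting salt;
  - protonation at the prenyl olefin followed by six-membered closure;
  - 1,2-alkyl shift of the cyclobutylcarbinyl cation (ring expansion) before proton loss;
  - loss of the proton at the (R) centre or a hydride shift, eroding its configuration;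
  - an unfavourable equilibrium that caps conversion whatever the catalyst.
- If only the first process interferes, the acetyl group would be exchanged for a non-participating silyl group, a change of spectator group within the same disconnection.
- Fallback (known chemistry). It cannot set out from a numbered compound, because it replaces 1 to 3 altogether; it comes back to the route at 4. Commercial (1R,5R)-(+)-α-pinene F1 of high enantiomeric purity would be oxidized at the allylic methylene (t-BuOOH, CrO3 cat., CH2Cl2) to (1R,5R)-(+)-verbenone F2. Cleavage of the enone double bond (RuCl3 cat., NaIO4, CCl4/MeCN/H2O) with loss of one carbon gives cis-pinononic acid F3, in which both ring centres and their cis relation come from the pinane bridge. Wittig methylenation of the acetyl group (Ph3P=CH2, 2.2 equiv, THF, 0 °C to limit epimerization) gives isopropenyl acid F4, and LiAlH4 in Et2O reduces it to 4.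

Step 8 (conjugate addition).
- What may go wrong: slow carbometalation of an electron-rich coumarin whose C4 is flanked by a peri hydroxyl, and protodeboronation of the alkenylboronic acid outrunning the addition.
- Fallback. It sets out from 6 and comes back at 14. Pechmann condensation of 6 with ethyl 3-oxohexanoate F5 (CF3CO2H or H2SO4) gives 5,7-dihydroxy-4-propylcoumarin F6. Acylation with 9 and AlCl3 as in step 6 gives the 8-tigloyl compound F7, and the quinine-catalysed oxa-Michael addition as in step 7 gives the 4-propyl tricyclic coumarin F8. Hydrogenation of its C3=C4 bond (H2, 3–4 atm, Pd/C, AcOH/EtOAc) has no facial bias and would give 14 together with its C4 epimer F9, to be separated by chromatography or crystallization. This is shorter but sacrifices half of the material.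

Step 10 (reductive alkylation).
- What may go wrong: slow condensation of a moderately nucleophilic phenol with a hindered aldehyde; tautomerization of the quinone methide to an alkenylphenol, with loss of the adjacent cyclobutane configuration; bis-arylation of the quinone methide; protonation of the isopropenyl group if a stronger acid is needed.
- Fallback. It sets out from 14 and 4 and comes back at 16; it changes the bond formation from condensation to cross-coupling. Bromination of 14 at C6 (NBS, MeCN, 0 °C) gives aryl bromide F10. Alcohol 4 is converted to the primary iodide F11 (I2, PPh3, imidazole, CH2Cl2; Appel-type). Zinc insertion (Zn dust, LiCl, THF, 30 °C) gives alkylzinc iodide F12, which is used without isolation in a Negishi coupling with F10 (Pd(OAc)2, a dialkylbiarylphosphine, THF, rt to 50 °C, with one extra equivalent of F12 to take up the phenol proton).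

Step 11 (dearomative prenylation).
- What may go wrong: O-alkylation that does not funnel to carbon; attack at the lactone-bearing ortho carbon; bond formation at the substituted allyl terminus (reverse prenyl); insufficient facial discrimination on a substrate that already carries five stereocentres.
- Migration of the lactone to the neighbouring phenoxide oxygen would be harmless, since both lactones give 19 after C-alkylation and opening.
- Fallback. It sets out from 16 and comes back at 18. The same palladium catalyst with allyl acetate in place of 17, the best-behaved electrophile for asymmetric dearomative allylation, would give the 6-allyl dienone F13. Cross-metathesis with 2-methylbut-2-ene (second-generation Grubbs catalyst, CH2Cl2, 40 °C) then turns allyl into prenyl; the 1,1-disubstituted isopropenyl group is a poor metathesis partner and should survive. If facial control remains incomplete, the C6 epimers are diastereomers and can be separated at this stage.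

## Further compounds

F1 | step 2 | (1R,5R)-(+)-α-pinene | CC1=CC[C@@H]2C[C@H]1C2(C)C
F2 | step 2 | (1R,5R)-(+)-verbenone | CC1=CC(=O)[C@@H]2C[C@H]1C2(C)C
F3 | step 2 | (1R,3S)-3-acetyl-2,2-dimethylcyclobutane-1-carboxylic acid (cis-pinononic acid) | CC(=O)[C@H]1C[C@@H](C(=O)O)C1(C)C
F4 | step 2 | (1R,3R)-2,2-dimethyl-3-(prop-1-en-2-yl)cyclobutane-1-carboxylic acid | C=C(C)[C@H]1C[C@@H](C(=O)O)C1(C)C
F5 | step 8 | ethyl 3-oxohexanoate | CCCC(=O)CC(=O)OCC
F6 | step 8 | 5,7-dihydroxy-4-propylcoumarin | CCCC1=CC(=O)Oc2cc(O)cc(O)c12
F7 | step 8 | 5,7-dihydroxy-8-[(E)-2-methylbut-2-enoyl]-4-propylcoumarin | C/C=C(\C)C(=O)c1c(O)cc(O)c2c1OC(=O)C=C2CCC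
F8 | step 8 | (8R,9S)-5-hydroxy-8,9-dimethyl-4-propyl-8,9-dihydro-2H,10H-benzo[1,2-b:3,4-b']dipyran-2,10-dione | CCCC1=CC(=O)Oc2c1c(O)cc1O[C@H](C)[C@H](C)C(=O)c12
F9 | step 8 | (4R,8R,9S)-5-hydroxy-8,9-dimethyl-4-propyl-3,4,8,9-tetrahydro-2H,10H-benzo[1,2-b:3,4-b']dipyran-2,10-dione (C4 epimer of 14) | CCC[C@@H]1CC(=O)Oc2c1c(O)cc1O[C@H](C)[C@H](C)C(=O)c12
F10 | step 10 | (4S,8R,9S)-6-bromo-5-hydroxy-8,9-dimethyl-4-propyl-3,4,8,9-tetrahydro-2H,10H-benzo[1,2-b:3,4-b']dipyran-2,10-dione | CCC[C@H]1CC(=O)Oc2c1c(O)c(Br)c1O[C@H](C)[C@H](C)C(=O)c12
F11 | step 10 | (1R,3R)-1-(iodomethyl)-2,2-dimethyl-3-(prop-1-en-2-yl)cyclobutane | C=C(C)[C@H]1C[C@@H](CI)C1(C)C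
F12 | step 10 | {[(1R,3R)-2,2-dimethyl-3-(prop-1-en-2-yl)cyclobutyl]methyl}zinc iodide | C=C(C)[C@H]1C[C@@H](C[Zn]I)C1(C)C
F13 | step 11 | (4S,6R,8R,9S)-6-{[(1S,3R)-2,2-dimethyl-3-(prop-1-en-2-yl)cyclobutyl]methyl}-8,9-dimethyl-6-(prop-2-enyl)-4-propyl-3,4,8,9-tetrahydro-2H-benzo[1,2-b:3,4-b']dipyran-2,5,10(6H)-trione | C=C(C)[C@H]1C[C@@H](C[C@@]2(CC=C)C(=O)C3=C(OC(=O)C[C@@H]3CCC)C4=C2O[C@H](C)[C@H](C)C4=O)C1(C)C
A1 | alternative 1 | ring A dienone: C7 ketone, C5 triisopropylsilyl ether, C8a ethyl ether, C8 with prenyl and cyclobutylmethyl groups, side chain as tert-butyl ester | C=C(C)[C@H]1C[C@@H](C[C@@]2(CC=C(C)C)C(=O)C([C@@H](CCC)CC(=O)OC(C)(C)C)=C(O[Si](C(C)C)(C(C)C)C(C)C)C=C2OCC)C1(C)C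
A2 | alternative 1 | 4-{[(1S,3R)-2,2-dimethyl-3-(prop-1-en-2-yl)cyclobutyl]methyl}-3-ethoxy-4-(3-methylbut-2-enyl)cyclobut-2-en-1-one (C4 configuration left open, it is lost on ring opening) | CCOC1=CC(=O)C1(CC=C(C)C)C[C@@H]2C[C@H](C(C)=C)C2(C)C
A3 | alternative 1 | tert-butyl (3S)-3-propyl-5-[tri(propan-2-yl)silyloxy]pent-4-ynoate | CCC[C@@H](CC(=O)OC(C)(C)C)C#CO[Si](C(C)C)(C(C)C)C(C)C
A4 | alternative 2 | (3R)-3-{[tert-butyl(diphenyl)silyl]oxymethyl}-2,2-dimethylcyclobutan-1-one | O=C1C[C@@H](CO[Si](c2ccccc2)(c2ccccc2)C(C)(C)C)C1(C)C
A5 | alternative 2 | 1-(trans-2,5-dimethylpyrrolidin-1-yl)-2-methylpropan-1-one (one enantiomer, drawn without its configuration) | CC(C)C(=O)N1C(C)CCC1C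
A6 | alternative 2 | tert-butyl(diphenyl)(prop-2-enyloxy)silane | C=CCO[Si](c1ccccc1)(c1ccccc1)C(C)(C)C
A7 | alternative 3 | methyl (2R)-2-{[(1S,3R)-2,2-dimethyl-3-(prop-1-en-2-yl)cyclobutyl]methyl}-2-[(2R,3S)-2,3-dimethyl-4-oxo-3,4-dihydro-2H-pyran-6-yl]-5-methylhex-4-enoate | C=C(C)[C@H]1C[C@@H](C[C@@](C2=CC(=O)[C@@H](C)[C@@H](C)O2)(CC=C(C)C)C(=O)OC)C1(C)C
A8 | alternative 3 | methyl 2-{[(1S,3R)-2,2-dimethyl-3-(prop-1-en-2-yl)cyclobutyl]methyl}-2-[(3Z)-1-methoxy-3-(triethylsilyloxy)penta-1,3-dienyl]-5-methylhex-4-enoate (C1=C2 geometry not defined) | C=C(C)[C@H]1C[C@@H](C[C@@](CC=C(C)C)(C(=O)OC)C(OC)=C/C(O[Si](CC)(CC)CC)=C/C)C1(C)C
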